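**Retrosynthetic overview**

1. The δ-lactone is made last. Its ester C–O bond and the bond between the isopropenyl-bearing carbon and the O-bearing carbon are cut, giving 3-methyl-2-oxobutanal and an (E)-allylboronate hung on the future spiro carbon (anti-selective allylboration, then lactonisation).
2. The allyl unit is placed on the ester-bearing carbon of bicyclic β-keto ester 8 by Pd-catalysed allylation with isoprene monoepoxide, on the convex face of the cis-fused bicycle.
3. 8 arises in one pot from monocyclic lactone ester 5 by a ring switch: Dieckmann closure of the cyclopentanone onto the lactone C=O (which becomes the ring ketone and releases the tertiary alkoxide), O-Boc capture of that alkoxide, then attack of the β-keto ester dianion on the carbonate, closing the γ-lactone through its C(=O)–C(CH3) bond.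
4. Enabling feature: the cyclopentanone C=O is the centre of a 1,3,5-tricarbonyl array (γ-lactone C=O on the methyl-bearing ring-fusion carbon, ester C=O on the spiro carbon), and the lactone oxygen on CMe2 is γ to both the ketone carbon and the lactone carbon. The O–CMe2–CH–C(CH3) chain can therefore lactonise onto either carbonyl, and it holds the carbonate over the enolate carbon (5-exo, cis-fusion enforced).
5. 5 comes from (S)-α-terpineol (source of the ring-fusion CH stereocentre) by alkene cleavage, haloform reaction, α-methylation and esterification. Ring order: temporary isomeric γ-lactone → cyclopentanone → γ-lactone → δ-lactone.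

Key step: step 5

Remark: (S)-(−)-α-terpineol of high enantiomeric purity is assumed to be commercially available; every other stereocentre is derived from it or set by reagent control.

**Route**

Step 1
Reactants: 1 (S)-(−)-α-terpineol
Product: 2 (4S)-5,5-dimethyl-4-(3-oxobutyl)oxolan-2-one
Conditions: RuCl3·xH2O (2 mol%), NaIO4 (4 equiv), MeCN/EtOAc/H2O, 0 °C → rt
Reagents that add atoms: sodium periodate, [Na+].[O-]I(=O)(=O)=O
Why: Ruthenium tetroxide generated in situ should cleave the trisubstituted ring alkene to a methyl ketone and a carboxylic acid, which the γ-tertiary hydroxyl captures at once as the γ-lactone (oxidative alkene cleavage/lactonisation); the stereocentre is not touched.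

Step 2
Reactants: 2 (4S)-5,5-dimethyl-4-(3-oxobutyl)oxolan-2-one
Product: 3 3-[(3S)-2,2-dimethyl-5-oxooxolan-3-yl]propanoic acid
Conditions: aq. NaOCl (3.5 equiv), NaOH, 1,4-dioxane/H2O, 0 °C → rt; then HCl to pH 1, rt
Reagents that add atoms: sodium hydroxide, [Na+].[OH-]
Why: Haloform reaction: exhaustive α-chlorination of the methyl ketone and C–C cleavage by hydroxide should give the carboxylate, while the lactone, opened reversibly by base, recloses on acidification; the stereocentre is β to both carbonyls and cannot epimerise.

Step 3
Reactants: 3 3-[(3S)-2,2-dimethyl-5-oxooxolan-3-yl]propanoic acid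
Product: 4 3-[(3S,4S)-2,2,4-trimethyl-5-oxooxolan-3-yl]propanoic acid
Conditions: LDA (2.2 equiv), THF, −78 °C; MeI (1.1 equiv), −78 → −20 °C; 1 M HCl
Reagents that add atoms: iodomethane, CI
Why: The carboxylate shields the side-chain CH2 from deprotonation, so the second equivalent of LDA should enolise only the lactone, and methyl iodide is expected to enter trans to the neighbouring side chain (lactone enolate alkylation); this centre becomes a carbanion again in step 5, so its configuration is not critical.

Step 4
Reactants: 4 3-[(3S,4S)-2,2,4-trimethyl-5-oxooxolan-3-yl]propanoic acid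
Product: 5 methyl 3-[(3S,4S)-2,2,4-trimethyl-5-oxooxolan-3-yl]propanoate
Conditions: MeI (1.5 equiv), K2CO3, DMF, rt
Reagents that add atoms: iodomethane, CI
Why: SN2 O-alkylation of the carboxylate should give the methyl ester under conditions too mild to enolise ester or lactone.

Step 5
Reactants: 5 methyl 3-[(3S,4S)-2,2,4-trimethyl-5-oxooxolan-3-yl]propanoate
Product: 8 methyl (3aS,6aS)-3,3,6a-trimethyl-1,6-dioxohexahydro-1H-cyclopenta[c]furan-5-carboxylate, via hydroxy keto ester 6 (not isolated), via Boc carbonate 7 (not isolated)
Conditions: LDA (1.1 equiv), THF, −78 → 0 °C; LDA (1.1 equiv), then Boc2O (1.05 equiv), −78 → 0 °C; LDA (2 equiv), −78 → 0 °C; 1 M HCl, 0 °C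
Reagents that add atoms: di-tert-butyl dicarbonate, CC(C)(C)OC(=O)OC(=O)OC(C)(C)C
Why: The first equivalent of LDA is expected to give the ester enolate (the side-chain CH2 is far more accessible than the methyl-bearing lactone α-CH), which adds 5-exo-trig to the lactone C=O; collapse of the adduct expels the ring oxygen, so the former lactone carbonyl becomes the cyclopentanone C=O and the stabilised β-keto ester enolate 6 with a free tertiary O–CMe2 group is reached, the sink of all reversible Claisen equilibria (Dieckmann condensation with an internal alkoxide leaving group). The second equivalent of base gives the hard tertiary alkoxide, which should be acylated by Boc2O in preference to the delocalised enolate (carbonate 7). Further LDA removes the only remaining acidic proton of the enolate, at the methyl-bearing α′-carbon (β-keto ester dianion), and this carbanion attacks the carbonate C=O 5-exo-trig and expels tert-butoxide, closing the γ-lactone by its C(=O)–C(CH3) bond; the closest known reaction type is the γ-acylation of β-keto ester dianions by esters and carbonates, here intramolecular. The new quaternary stereocentre is dictated by the neighbouring ring CH that carries the O–CMe2 arm: two five-membered rings can only be cis-fused, so the carbonyl enters on the face of that arm and the methyl group is left on the face of the ring-fusion hydrogen. The selectivity needed is attack by the α′-carbon and not by the ester-bearing enolate carbon; it is secured because the dianion reacts at its more basic, non-stabilised terminus and closure at the other carbon would require a bridged bicyclo[3.2.1] lactone, while loss of the other alkoxide from the tetrahedral intermediate would only give a tert-butyl ester that relactonises to the same product.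

Step 6
Reactants: 8 methyl (3aS,6aS)-3,3,6a-trimethyl-1,6-dioxohexahydro-1H-cyclopenta[c]furan-5-carboxylate; 9 2-methyl-2-vinyloxirane (racemic)
Product: 10 methyl (3aS,5R,6aS)-5-[(2E)-4-hydroxy-3-methylbut-2-en-1-yl]-3,3,6a-trimethyl-1,6-dioxohexahydro-1H-cyclopenta[c]furan-5-carboxylate
Conditions: Pd(PPh3)4 (5 mol%), THF, 0 °C → rt
Reagents that add atoms: none
Why: Tsuji–Trost allylation under neutral conditions: Pd(0) opens the vinyl epoxide (its stereocentre is lost) to a zwitterionic π-allyl complex whose alkoxide deprotonates the β-keto ester, and the enolate should attack the unsubstituted allyl terminus (1,4-addition, E-alkene from the syn complex) on the convex face of the bicycle, syn to the angular methyl and ring-fusion hydrogen and away from the lactone ring with its inward-pointing CMe2 methyl, which sets the quaternary (5R) carbon.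

Step 7
Reactants: 10 methyl (3aS,5R,6aS)-5-[(2E)-4-hydroxy-3-methylbut-2-en-1-yl]-3,3,6a-trimethyl-1,6-dioxohexahydro-1H-cyclopenta[c]furan-5-carboxylate
Product: 11 methyl (3aS,5R,6aS)-3,3,6a-trimethyl-5-[(2E)-3-methyl-4-(4,4,5,5-tetramethyl-1,3,2-dioxaborolan-2-yl)but-2-en-1-yl]-1,6-dioxohexahydro-1H-cyclopenta[c]furan-5-carboxylate
Conditions: B2pin2 (1.2 equiv), [Pd(MeCN)4](BF4)2 (5 mol%), DMSO/MeOH, rt
Reagents that add atoms: bis(pinacolato)diboron, CC1(C)OB(OC1(C)C)B1OC(C)(C)C(C)(C)O1
Why: Pd-catalysed direct borylation of an allylic alcohol: ionisation to the π-allyl complex and transmetalation with the diboron should place boron on the less hindered terminus and give the thermodynamically preferred (E)-allylboronate (any Z-alcohol from step 6 should converge through the same π-allyl complex), under neutral conditions that spare the non-enolisable tricarbonyl array; no stereocentre is formed.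

Step 8
Reactants: 12 3-methylbutan-2-one
Product: 13 3-methyl-2-oxobutanal
Conditions: SeO2 (1 equiv), 1,4-dioxane/H2O (cat.), reflux; distillation
Reagents that add atoms: selenium dioxide, O=[Se]=O
Why: Riley oxidation: selenium dioxide should oxidise the methyl group, the only α-position that can deliver a 1,2-dicarbonyl compound, to the aldehyde.

Step 9
Reactants: 11 methyl (3aS,5R,6aS)-3,3,6a-trimethyl-5-[(2E)-3-methyl-4-(4,4,5,5-tetramethyl-1,3,2-dioxaborolan-2-yl)but-2-en-1-yl]-1,6-dioxohexahydro-1H-cyclopenta[c]furan-5-carboxylate; 13 3-methyl-2-oxobutanal
Product: 15 (3aS,5R,6aS,5′S,6′S)-3,3,6a-trimethyl-6′-(2-methylpropanoyl)-5′-(prop-1-en-2-yl)hexahydrospiro[cyclopenta[c]furan-5,3′-oxane]-1,2′,6-trione (CNP0216954.1), via hydroxy ester 14 (not isolated)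
Conditions: (S)-TRIP (10 mol%), 4 Å MS, PhMe, −30 °C; aq. work-up; then CSA (10 mol%), PhMe, 40 °C
Reagents that add atoms: none
Why: Allylboration of the aldehyde carbonyl through a closed chair-like six-membered transition state with allylic transposition creates the isopropenyl group, the (E)-γ-substituent sitting equatorial so that the anti pair of new centres results, while the chiral phosphoric acid (hydrogen-bonded to a boronate oxygen and the formyl C–H) is expected, by analogy with its established sense of induction, to direct attack to the Si face and so give the (S,S) configuration; acid-catalysed attack of the new secondary hydroxyl on the neighbouring methyl ester then closes the δ-lactone (6-exo-trig lactonisation).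

**Compound list**

1 | (S)-(−)-α-terpineol, 2-[(1S)-4-methylcyclohex-3-en-1-yl]propan-2-ol | CC1=CC[C@H](CC1)C(C)(C)O | starting material
2 | (4S)-5,5-dimethyl-4-(3-oxobutyl)oxolan-2-one | CC(=O)CC[C@H]1CC(=O)OC1(C)C | intermediate
3 | 3-[(3S)-2,2-dimethyl-5-oxooxolan-3-yl]propanoic acid | OC(=O)CC[C@H]1CC(=O)OC1(C)C | intermediate
4 | 3-[(3S,4S)-2,2,4-trimethyl-5-oxooxolan-3-yl]propanoic acid | OC(=O)CC[C@H]1[C@H](C)C(=O)OC1(C)C | intermediate
5 | methyl 3-[(3S,4S)-2,2,4-trimethyl-5-oxooxolan-3-yl]propanoate | COC(=O)CC[C@H]1[C@H](C)C(=O)OC1(C)C | intermediate
6 | methyl (3S,4S)-4-(2-hydroxypropan-2-yl)-3-methyl-2-oxocyclopentane-1-carboxylate (lithium enolate/alkoxide in the flask; C-1 is an enolate carbon) | COC(=O)C1C[C@H](C(C)(C)O)[C@H](C)C1=O | intermediate (not isolated)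
7 | methyl (3S,4S)-4-[2-(tert-butoxycarbonyloxy)propan-2-yl]-3-methyl-2-oxocyclopentane-1-carboxylate (lithium enolate in the flask) | COC(=O)C1C[C@H](C(C)(C)OC(=O)OC(C)(C)C)[C@H](C)C1=O | intermediate (not isolated)
8 | methyl (3aS,6aS)-3,3,6a-trimethyl-1,6-dioxohexahydro-1H-cyclopenta[c]furan-5-carboxylate (C-5 epimers/enol; C-5 is set in step 6) | COC(=O)C1C[C@@H]2C(C)(C)OC(=O)[C@]2(C)C1=O | intermediate
9 | 2-methyl-2-vinyloxirane (isoprene monoepoxide, racemic) | CC1(CO1)C=C | starting material
10 | methyl (3aS,5R,6aS)-5-[(2E)-4-hydroxy-3-methylbut-2-en-1-yl]-3,3,6a-trimethyl-1,6-dioxohexahydro-1H-cyclopenta[c]furan-5-carboxylate | COC(=O)[C@]1(C/C=C(\C)CO)C[C@@H]2C(C)(C)OC(=O)[C@]2(C)C1=O | intermediate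
11 | methyl (3aS,5R,6aS)-3,3,6a-trimethyl-5-[(2E)-3-methyl-4-(4,4,5,5-tetramethyl-1,3,2-dioxaborolan-2-yl)but-2-en-1-yl]-1,6-dioxohexahydro-1H-cyclopenta[c]furan-5-carboxylate | COC(=O)[C@]1(C/C=C(\C)CB2OC(C)(C)C(C)(C)O2)C[C@@H]3C(C)(C)OC(=O)[C@]3(C)C1=O | intermediate
12 | 3-methylbutan-2-one | CC(C)C(C)=O | starting material
13 | 3-methyl-2-oxobutanal | CC(C)C(=O)C=O | intermediate
14 | methyl (3aS,5R,6aS)-5-[(2S,3S)-3-hydroxy-5-methyl-4-oxo-2-(prop-1-en-2-yl)hexyl]-3,3,6a-trimethyl-1,6-dioxohexahydro-1H-cyclopenta[c]furan-5-carboxylate | COC(=O)[C@]1(C[C@@H](C(C)=C)[C@H](O)C(=O)C(C)C)C[C@@H]2C(C)(C)OC(=O)[C@]2(C)C1=O | intermediate (not isolated)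
15 | (3aS,5R,6aS,5′S,6′S)-3,3,6a-trimethyl-6′-(2-methylpropanoyl)-5′-(prop-1-en-2-yl)hexahydrospiro[cyclopenta[c]furan-5,3′-oxane]-1,2′,6-trione (CNP0216954.1) | C=C(C)[C@@H]1C[C@]2(C[C@@H]3C(C)(C)OC(=O)[C@]3(C)C2=O)C(=O)O[C@@H]1C(=O)C(C)C | target

**Step count and risks**

Total step count: 9. Longest linear sequence: 8 (steps 1–7 and 9); step 8 is a one-step side branch.

Steps most likely to fail:

1. Step 5. The second deprotonation, at the hindered methyl-bearing carbon of the enolate, may be too slow; the Boc group may then migrate to the enolate oxygen or be attacked by the wrong carbon. In the first stage, enolisation of the lactone α-CH may also compete with ester enolisation. The fallback sets out from 7 and comes back at 10. The sequence would be stopped after the Boc2O stage and 7 isolated. Its β-keto ester would be allylated with 9 under the neutral Pd(0) conditions of step 6; attack anti to the 1,3-related CMe2OBoc group (and the cis methyl) should give the same configuration at the quaternary carbon, in the allylated Boc carbonate F1. F1 has only one enolisable position left, the methyl-bearing α-carbon of the ketone, so LiHMDS (2.1 equiv, the first for the hydroxyl; THF, −78 → 0 °C) should close the γ-lactone by a simple mono-enolate Claisen acylation of the carbonate, again through the C(=O)–C(CH3) bond and necessarily cis-fused, to give 10.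

2. Step 9. The catalyst may not control the aldehyde face well enough against an uncatalysed addition to the very electrophilic glyoxal. Any (Z)-boronate would erode the anti relationship, and the centre α to the ketone may epimerise during lactonisation. The fallback sets out from 8 and comes back at 14. Alkylation of 8 with prenyl bromide (K2CO3, acetone), on the convex face as in step 6, would give the prenylated keto ester F2. A chiral Lewis acid that binds 13 through both carbonyl oxygens (Cu(II)–bis(oxazoline) or Ni(II)–N,N′-dioxide type) would then mediate a carbonyl-ene reaction. C–C bond formation at the less substituted alkene carbon with hydrogen transfer from a methyl group gives the isopropenyl group and the secondary alcohol of 14 in one step, the aldehyde face being fixed by two-point binding. The relative configuration of the two new centres would have to be established and the diastereomers separated. Lactonisation as in step 9 follows.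

3. Step 7. The π-allyl palladium intermediate may undergo β-hydride elimination to a diene, the allylboronate may protodeboronate, or the alkene geometry may scramble. The fallback sets out from 10 and comes back at 14, without boron. An Appel reaction (CBr4, PPh3, CH2Cl2, 0 °C) would give the allylic bromide F3. A Nozaki–Hiyama–Kishi-type addition (CrCl2, THF, 0 °C) to 13 follows; the allylchromium species equilibrates to the E form and should react through a chair transition state at the aldehyde only, giving the anti adduct whatever the bromide geometry. 14 would then be obtained together with the other anti diastereomer, to be separated unless a chiral ligand for chromium is added. Lactonisation as in step 9 follows.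

Further compounds
F1 | step 5 | methyl (1R,3S,4S)-4-[2-(tert-butoxycarbonyloxy)propan-2-yl]-1-[(2E)-4-hydroxy-3-methylbut-2-en-1-yl]-3-methyl-2-oxocyclopentane-1-carboxylate | COC(=O)[C@]1(C/C=C(\C)CO)C[C@H](C(C)(C)OC(=O)OC(C)(C)C)[C@H](C)C1=O
F2 | step 9 | methyl (3aS,5R,6aS)-3,3,6a-trimethyl-5-(3-methylbut-2-en-1-yl)-1,6-dioxohexahydro-1H-cyclopenta[c]furan-5-carboxylate | COC(=O)[C@]1(CC=C(C)C)C[C@@H]2C(C)(C)OC(=O)[C@]2(C)C1=O
F3 | step 7 | methyl (3aS,5R,6aS)-5-[(2E)-4-bromo-3-methylbut-2-en-1-yl]-3,3,6a-trimethyl-1,6-dioxohexahydro-1H-cyclopenta[c]furan-5-carboxylate | COC(=O)[C@]1(C/C=C(\C)CBr)C[C@@H]2C(C)(C)OC(=O)[C@]2(C)C1=O
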